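The quinone ring (C1 and C4 carbonyls, C2 and C5 hydroxyls, C3 methyl, C6 pentadecenyl) is cut at C2–C3 and C4–C5. This separates the two-carbon unit C3–C4, an ynol ether (1-ethoxypropyne), from the four-carbon unit C5–C6–C1–C2, carried by a squarate-derived cyclobutenone ketal that already holds the side chain. Heating both should start a pericyclic cascade (ring opening to a vinylketene, [2+2] cycloaddition, ring opening, 6π closure) that inserts the alkyne between C2 and C5 and delivers the ring at quinone oxidation level as an ortho-quinone monoketal. The step exploits the three oxygenated carbons C1, C2, C5 around C6, the polarised C3–C4 pair, and the tautomerism between 4,5-dihydroxy-1,2-quinone and 2,5-dihydroxy-1,4-quinone.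

Key step: step 5

Remark (assumption): (Z)-pentadec-10-enoic acid (sold as the fatty acid standard cis-10-pentadecenoic acid) and 1-ethoxyprop-1-yne are taken as purchasable. The 2,5-dihydroxy-1,4-quinone drawn for the target and its proton-shifted forms are one compound, so the tautomer reached first in the last step is immaterial.

Step 1
Reactants: 1 (Z)-pentadec-10-enoic acid
Product: 2 (Z)-pentadec-10-en-1-ol
Conditions: LiAlH4, THF, 0 °C to rt; then H2O, aq. NaOH
Reagents that add atoms: none
Why: Hydride reduction of the carboxylic acid with LiAlH4 should give the primary alcohol, while the isolated Z-alkene, the only stereo-element of the target, is inert to the reagent.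

Step 2
Reactants: 2 (Z)-pentadec-10-en-1-ol
Product: 3 (Z)-15-iodopentadec-5-ene
Conditions: I2, PPh3, imidazole, CH2Cl2, 0 °C to rt
Reagents that add atoms: iodine (II)
Why: Appel-type iodination (SN2 displacement of the alkoxyphosphonium ion by iodide) should give the primary iodide needed for clean halogen–lithium exchange without touching the Z-alkene.

Step 3
Reactants: 4 dimethyl squarate (3,4-dimethoxycyclobut-3-ene-1,2-dione)
Product: 5 2,3,4,4-tetramethoxycyclobut-2-en-1-one
Conditions: MeOSiMe3 (2.5 equiv), Me3SiOTf (cat.), CH2Cl2, −78 °C to rt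
Reagents that add atoms: methoxytrimethylsilane (CO[Si](C)(C)C)
Why: Noyori-type acetalisation with a silyl ether under Me3SiOTf catalysis should stop at the monoketal, because the remaining carbonyl is then an isolated vinylogous ester carbonyl that has lost the activation by its carbonyl neighbour.

Step 4
Reactants: 3 (Z)-15-iodopentadec-5-ene; 5 2,3,4,4-tetramethoxycyclobut-2-en-1-one
Product: 9 2,4,4-trimethoxy-3-[(Z)-pentadec-10-enyl]cyclobut-2-en-1-one, via [(Z)-pentadec-10-enyl]lithium 6 (not isolated), via lithium tertiary alkoxide 7 (not isolated), via tertiary trifluoroacetate 8 (not isolated)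
Conditions: 3, t-BuLi (2.1 equiv), Et2O–pentane, −78 °C; then 5, THF, −78 °C; then (CF3CO)2O, −78 °C; then aq. NaHCO3, −78 °C to rt
Reagents that add atoms: water (O)
Why: Iodine–lithium exchange gives 6, which adds 1,2 to the only carbonyl of 5; trifluoroacetylation of alkoxide 7 and ionisation of 8 give a methoxy-stabilised cyclobutenyl cation that water captures at its methoxy-bearing terminus with loss of methanol (the squarate carbinol-to-cyclobutenone 1,3-carbonyl transposition), which places the chain β and a methoxy group α to the new carbonyl while the ketal survives, and the racemic stereocentre of 7 and 8 is destroyed.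

Step 5
Reactants: 9 2,4,4-trimethoxy-3-[(Z)-pentadec-10-enyl]cyclobut-2-en-1-one; 10 1-ethoxyprop-1-yne
Product: 14 3-ethoxy-4,6,6-trimethoxy-2-methyl-5-[(Z)-pentadec-10-enyl]cyclohexa-2,4-dien-1-one, via vinylketene 11 (not isolated), via vinylcyclobutenone 12 (not isolated), via dienylketene 13 (not isolated)
Conditions: 10 (3 equiv), toluene (0.5 M), 90 °C, sealed tube, argon, dark
Reagents that add atoms: none
Why: Proposed new method: heating 9 should cause 4π electrocyclic opening to the (dimethoxyvinyl)ketene 11, whose ketene C=C bond undergoes a [2+2] cycloaddition with ynol ether 10 that joins the ketene carbonyl carbon to the methyl-bearing alkyne carbon and the methoxy-bearing ketene carbon to the ethoxy-bearing alkyne carbon, so that both new ring bonds form at once and every atom of 9 and 10 is kept. The 4-vinylcyclobutenone 12 should then open (4π, methoxy outward, vinyl inward) to the Z-dienylketene 13, which closes the six-membered carbocycle by a thermal disrotatory 6π electrocyclisation onto the ketene acetal terminus. The closest known reaction type is the Danheiser benzannulation of cyclobutenones with alkoxyalkynes, which has not been shown for squarate-derived 4,4-dialkoxycyclobutenones. Because the terminus carries two methoxy groups, tautomerisation to a phenol is blocked and the product stays at quinone oxidation level as an ortho-quinone monoketal, so no oxidation step is needed. No stereocentre is present in 14 (the quaternary centre of 12 is racemic and transient). The selectivities needed are the regiochemistry of the [2+2] step, secured by the strong polarisation of the ynol ether toward its methyl-bearing carbon, and intermolecular capture of 11 ahead of its self-reaction, secured by the excess of 10 at high concentration.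

Step 6
Reactants: 14 3-ethoxy-4,6,6-trimethoxy-2-methyl-5-[(Z)-pentadec-10-enyl]cyclohexa-2,4-dien-1-one
Product: 17 2,5-dihydroxy-3-methyl-6-[(Z)-pentadec-10-enyl]cyclohexa-2,5-diene-1,4-dione, via ortho-quinone 15 (not isolated), via ethoxy hydroxy quinone 16 (not isolated)
Conditions: 1 M HCl, THF, rt; then 2 M NaOH, rt; then HCl to pH 2
Reagents that add atoms: water (O)
Why: Acid-catalysed ketal hydrolysis unmasks ortho-quinone 15, whose two alkoxy groups are vinylogous esters and should leave by addition–elimination (the first in acid from the electrophilic ortho-quinone to give 16, drawn for loss of methoxy first although the other order gives the same product, the second with hydroxide), and tautomerisation gives the 2,5-dihydroxy-1,4-quinone 17, with no stereocentre involved and the Z-alkene inert to dilute acid and base.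

Compound list
1 | (Z)-pentadec-10-enoic acid | CCCC/C=C\CCCCCCCCC(=O)O | starting material
2 | (Z)-pentadec-10-en-1-ol | CCCC/C=C\CCCCCCCCCO | intermediate
3 | (Z)-15-iodopentadec-5-ene | CCCC/C=C\CCCCCCCCCI | intermediate
4 | dimethyl squarate (3,4-dimethoxycyclobut-3-ene-1,2-dione) | COC1=C(OC)C(=O)C1=O | starting material
5 | 2,3,4,4-tetramethoxycyclobut-2-en-1-one | COC1=C(OC)C(OC)(OC)C1=O | intermediate
6 | [(Z)-pentadec-10-enyl]lithium | [Li]CCCCCCCCC/C=C\CCCC | intermediate
7 | lithium 2,3,4,4-tetramethoxy-1-[(Z)-pentadec-10-enyl]cyclobut-2-en-1-olate (racemic) | [Li+].[O-]C1(CCCCCCCCC/C=C\CCCC)C(OC)=C(OC)C1(OC)OC | intermediate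
8 | 2,3,4,4-tetramethoxy-1-[(Z)-pentadec-10-enyl]cyclobut-2-en-1-yl trifluoroacetate (racemic) | O=C(OC1(CCCCCCCCC/C=C\CCCC)C(OC)=C(OC)C1(OC)OC)C(F)(F)F | intermediate
9 | 2,4,4-trimethoxy-3-[(Z)-pentadec-10-enyl]cyclobut-2-en-1-one | COC1=C(CCCCCCCCC/C=C\CCCC)C(OC)(OC)C1=O | intermediate
10 | 1-ethoxyprop-1-yne | CC#COCC | starting material
11 | 2,4,4-trimethoxy-3-[(Z)-pentadec-10-enyl]buta-1,3-dien-1-one (vinylketene) | O=C=C(OC)C(CCCCCCCCC/C=C\CCCC)=C(OC)OC | intermediate
12 | 3-ethoxy-4-methoxy-2-methyl-4-[2,2-dimethoxy-1-((Z)-pentadec-10-enyl)ethenyl]cyclobut-2-en-1-one (racemic) | O=C1C(C)=C(OCC)C1(OC)C(CCCCCCCCC/C=C\CCCC)=C(OC)OC | intermediate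
13 | (3Z)-3-ethoxy-4,6,6-trimethoxy-2-methyl-5-[(Z)-pentadec-10-enyl]hexa-1,3,5-trien-1-one (dienylketene) | O=C=C(C)/C(OCC)=C(OC)\C(CCCCCCCCC/C=C\CCCC)=C(OC)OC | intermediate
14 | 3-ethoxy-4,6,6-trimethoxy-2-methyl-5-[(Z)-pentadec-10-enyl]cyclohexa-2,4-dien-1-one (ortho-quinone monoketal) | O=C1C(C)=C(OCC)C(OC)=C(CCCCCCCCC/C=C\CCCC)C1(OC)OC | intermediate
15 | 4-ethoxy-5-methoxy-3-methyl-6-[(Z)-pentadec-10-enyl]cyclohexa-3,5-diene-1,2-dione | O=C1C(=O)C(C)=C(OCC)C(OC)=C1CCCCCCCCC/C=C\CCCC | intermediate
16 | 2-ethoxy-5-hydroxy-3-methyl-6-[(Z)-pentadec-10-enyl]cyclohexa-2,5-diene-1,4-dione | CCOC1=C(C)C(=O)C(O)=C(CCCCCCCCC/C=C\CCCC)C1=O | intermediate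
17 | 2,5-dihydroxy-3-methyl-6-[(Z)-pentadec-10-enyl]cyclohexa-2,5-diene-1,4-dione | CCCC/C=C\CCCCCCCCCC1=C(O)C(=O)C(C)=C(O)C1=O | target

Total step count: 6. Longest linear sequence: 5 steps (steps 1, 2, 4, 5, 6); step 3 is a one-step side branch.

Steps most likely to fail

Step 5 (labelled step). The vinylketene may be consumed before the ynol ether captures it, by attack of the inward methoxy oxygen on the ketene carbon or by self-dimerisation. The ynol ether may also lose ethylene thermally, or the dienone product may dimerise by Diels–Alder reaction. The fallback uses known chemistry, forms the same two ring bonds, sets out from 9 and comes back at 17. Hydrolysis of the ketal of 9 (1 M HCl, THF, rt) would give 3-methoxy-4-[(Z)-pentadec-10-enyl]cyclobut-3-ene-1,2-dione F1. Insertion of ClCo(PPh3)3 (monovalent cobalt) into the bond between the two carbonyl carbons (benzene, rt) would give the chlorobis(triphenylphosphine) maleoylcobalt metallacycle F2 (trivalent cobalt). Reaction of this complex with alkyne 10 after chloride abstraction (AgBF4, MeCN), the known quinone synthesis from maleoylcobalt complexes and alkynes, would give 2-ethoxy-5-methoxy-3-methyl-6-[(Z)-pentadec-10-enyl]cyclohexa-2,5-diene-1,4-dione F3. By analogy with terminal alkynes, the cation-stabilising ethoxy-bearing carbon is expected to join the vinylogous ester acyl carbon; the regioisomeric quinone, if formed, would be separated. Hydrolysis of both vinylogous esters (2 M NaOH, EtOH, rt; then HCl) would give 17.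

Step 6. The liberated ortho-quinone may decompose (ring contraction, addition of water at a carbonyl carbon) before its alkoxy groups are exchanged, or the second alkoxy group may be cleaved incompletely. The fallback avoids the free ortho-quinone by a redox detour; it sets out from 14 and comes back at 17. Reduction of the quinone monoketal (Zn, AcOH, rt) with loss of methanol would give 3-ethoxy-4,6-dimethoxy-2-methyl-5-[(Z)-pentadec-10-enyl]phenol F4. Oxidative demethylation of this para-methoxyphenol ((NH4)2Ce(NO3)6, MeCN–H2O, 0 °C) would give the 2-ethoxy-5-methoxy-1,4-quinone F3 described above. Its hydrolysis (2 M NaOH, EtOH, rt; then HCl) would give 17.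

Step 4. Electron-transfer side reactions (Wurtz-type coupling) may erode the halogen–lithium exchange, and the ketal may ionise in competition with the tertiary trifluoroacetate during the anhydride quench, which would erase the distinction between the two carbonyl positions. The fallback changes the organometallic and separates addition from rearrangement; it sets out from 2 and comes back at 9. Bromination of 2 (CBr4, PPh3, CH2Cl2, 0 °C) would give (Z)-15-bromopentadec-5-ene F5. Magnesium insertion (Mg, THF) would give [(Z)-pentadec-10-enyl]magnesium bromide F6. Its 1,2-addition to 5 (THF, −78 to 0 °C; aq. NH4Cl) would give the isolable carbinol 2,3,4,4-tetramethoxy-1-[(Z)-pentadec-10-enyl]cyclobut-2-en-1-ol F7. This would be rearranged separately under mild acid catalysis (cat. HCl, wet CH2Cl2, 0 °C) to 9.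

Further compounds
F1 | step 5 | 3-methoxy-4-[(Z)-pentadec-10-enyl]cyclobut-3-ene-1,2-dione | COC1=C(CCCCCCCCC/C=C\CCCC)C(=O)C1=O
F2 | step 5 | 1-chloro-3-methoxy-4-[(Z)-pentadec-10-enyl]-1,1-bis(triphenylphosphine)cobaltacyclopent-3-ene-2,5-dione (trivalent cobalt) | COC1=C(CCCCCCCCC/C=C\CCCC)C(=O)[Co-2](Cl)([P+](c2ccccc2)(c2ccccc2)c2ccccc2)([P+](c2ccccc2)(c2ccccc2)c2ccccc2)C1=O
F3 | step 5 | 2-ethoxy-5-methoxy-3-methyl-6-[(Z)-pentadec-10-enyl]cyclohexa-2,5-diene-1,4-dione | CCOC1=C(C)C(=O)C(OC)=C(CCCCCCCCC/C=C\CCCC)C1=O
F4 | step 6 | 3-ethoxy-4,6-dimethoxy-2-methyl-5-[(Z)-pentadec-10-enyl]phenol | CCOc1c(C)c(O)c(OC)c(CCCCCCCCC/C=C\CCCC)c1OC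
F5 | step 4 | (Z)-15-bromopentadec-5-ene | CCCC/C=C\CCCCCCCCCBr
F6 | step 4 | [(Z)-pentadec-10-enyl]magnesium bromide | CCCC/C=C\CCCCCCCCC[Mg]Br
F7 | step 4 | 2,3,4,4-tetramethoxy-1-[(Z)-pentadec-10-enyl]cyclobut-2-en-1-ol (racemic) | COC1=C(OC)C(OC)(OC)C1(O)CCCCCCCCC/C=C\CCCC
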